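The product came late. Four flasks were to be fed alike, with rising partner, and two earlier runs were at hand.

| flask | substrate | partner | reagent | remark | time |
|---|---|---|---|---|---|
| maple | 0.17 M | 0.22 M | 0.17 M (fed, over 15 h) | run made earlier |  |
| larch | 0.17 M | 0.69 M | 0.17 M (fed, over 15 h) | run made earlier |  |
| Saturday's | 0.17 M | 0.250 M | 0.170 M (fed, over 15 h) |  | 15 h |
| Wednesday's | 0.17 M | 0.500 M | 0.170 M (fed, over 15 h) |  | 15 h |
| Thursday's | 0.17 M | 1.00 M | 0.170 M (fed, over 15 h) |  | 15 h |
| Monday's | 0.17 M | 2.00 M | 0.170 M (fed, over 15 h) |  | 15 h |

| run | time / h | product / % | substrate / % |
|---|---|---|---|
| maple | 0.833 | 0.1 | 99.5 |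
| maple | 2.00 | 0.1 | 98.8 |
| maple | 5.00 | 0.4 | 91.9 |
| maple | 10.0 | 3.3 | 78.2 |
| larch | 2.50 | 0 | 97.4 |
| larch | 5.00 | 0.9 | 93.4 |
| larch | 8.00 | 2.8 | 87.1 |
| larch | 10.0 | 6.4 | 82.8 |

(scatter of a reading: 0.3 percentage points)

- "hardly changes" means that all values lie within two and a half points (for a concentration: within two and a half percent of the largest)

* amount of product at the end, in percent of the substrate charged for Saturday's, Wednesday's, Thursday's, Monday's, in this order
* how the row runs (rises, then falls / falls all the way / rises all the way / hardly changes / falls, then rises)

I built the flask up one process at a time. I began with one step, substrate and reagent giving product at once, in which product follows the feed, and 66.7% of the reagent had gone in by 10.0 h. But the maple run had lost 21.8% of its substrate by then, less than the feed, so I added a reagent stock that was consumed slowly. The larch run, with more partner, lost 17.2%, less than the maple run, so I let the partner draw on that stock too.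

Then came the lag, an induction period: the maple run held 3.3% product at that time. A ramp entering integrators in series gains 1 in its early power of time with each integrator. Between 5.00 h and 10.0 h the larch run gave 2.83 for the time order, the slope of the logarithm of product against the logarithm of time. The maple run read 3.04, though such small readings carry a scatter of 0.3 percentage points. The substrate loss in the larch run had order 1.38. The rate of product in the larch run thus read as a power 1.83 of time, which pointed to a stock made in the flask and growing during the feed.

Carrying the maple product to 15 h at that order, I reckoned 10.4%. The two runs gave a partner order of 0.579, so I reckoned 11.2% for Saturday's flask and 16.7% for Wednesday's. I gave no figure for Thursday's or Monday's flask, whose partner lay above the larch charge.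

The forecast gave 9%, 14%, 16.5% and 15%, a row that rises, then falls, holding that “the scavenging eventually outweighs the faster capture”. For Saturday's and Wednesday's flasks it stood below my figures .

The flasks gave 11.8%, 16.5%, 17.7% and 14.3%, and the row ran as the forecast said: rises, then falls.

    substrate + reagent → open intermediate (k = 1.10 M⁻¹ h⁻¹)
    reagent + partner → second intermediate (k = 0.350 M⁻¹ h⁻¹)
    open intermediate + second intermediate → product (k = 5.50 M⁻¹ h⁻¹)
    reagent ⇌ dormant form (K = 0.760, k = 0.390 h⁻¹)

In Saturday's flask the time order between 7.50 h and 15.0 h came to 3.05, beside the 2.83 read from the larch run, and the open intermediate rose from 13.0% to 25.0%. The gradual adding and the short time held that flask's product down, in part: added at once it gave 25.2%, and left to 150 h it gave 38.5%. In Monday's flask the order over the same times came to 2.20, lower than in Saturday's flask, with the open intermediate down from 4.65% to 2.98%.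

All runs are simulated from invented constants, noise included.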